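The readings are simulated with made-up constants; the scatter is artificial.

Early times first: what was charged, what was read, and what is asked?

| setting | south | north-west | south-west | violet | amber | ochre | grey |
|---|---|---|---|---|---|---|---|
| substrate | 10 mM | 6.7 mM | 15 mM | 10 mM | 10 mM (fed, over 12 h) | 10 mM (fed, over 12 h) | 10 mM (in portions, 2, over 12 h) |
| partner | 1.1 equiv | 1.1 equiv | 1.1 equiv | 1.10 equiv (fed, over 12 h) | 1.10 equiv | 1.10 equiv | 1.10 equiv |
| temperature | −5 °C | 6 °C | −5 °C | 0 °C | 0 °C |  | 0 °C |
| remark | run made earlier | run made earlier | run made earlier | all else is in the flask from the start; the feed brings no volume worth counting | all else is in the flask from the start; the feed brings no volume worth counting | the addition at −40 °C, then warmed to 0 °C; the feed brings no volume worth counting | first portion at the start, last at 12 h |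
| time |  |  |  | 20 h | 20 h | 20 h | 20 h |

| run | time / h | target / % | substrate / % |
|---|---|---|---|
| south | 1.50 | 25.9 | 72.9 |
| south | 3.00 | 44.7 | 54.8 |
| south | 6.00 | 65.0 | 34.8 |
| south | 10.0 | 78.7 | 20.7 |
| south | 20.0 | 89.9 | 7.8 |
| north-west | 1.33 | 40.2 | 57.6 |
| north-west | 2.50 | 57.2 | 40.5 |
| north-west | 5.00 | 77.8 | 23.0 |
| north-west | 8.00 | 86.8 | 13.1 |
| north-west | 15.0 | 92.3 | 6.9 |
| south-west | 1.33 | 28.5 | 72.1 |
| south-west | 4.00 | 57.9 | 42.5 |
| south-west | 8.00 | 78.7 | 22.3 |
| south-west | 12.0 | 85.3 | 12.2 |
| south-west | 15.0 | 88.4 | 10.1 |

(each reading ± 1 percentage point)

- a reading or a percentage of target counts all its forms, free or not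

- the best flask by amount of target, in percent of the substrate charged; "all alike" if 1.5 percentage points covers them all (violet / amber / ochre / grey / all alike)
- amount of target at the end, in percent of the substrate charged, violet
- amount of target at the end, in percent of the substrate charged, amber
- amount of target at the end, in percent of the substrate charged, ochre
- amount of target at the end, in percent of the substrate charged, grey

How does the pace depend on strength? South and south-west share a temperature and equivalents, and south-west has 1.50 times the charge. South has 20.7% of its substrate left after 10.0 h, south-west 22.3% after 8.00 h. That is nearly the same fraction, so the time shrinks by a factor of 1.25, smaller than the factor on the charge. As a reading, that puts the total order 0.550 above first order. I give substrate, the limiting reagent by charge, order one, and partner about 0.5.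

Then what does a slow feed cost? Take the even case as zero. A first-order species fed steadily arrives on average halfway through, so it gives away 6.00 h, and if both species were first order, feeding either would cost the same. Partner departs from this: at fed fraction f its strength goes as the root of f, whose mean over a steady feed is 0.667, so feeding it gives away 4.00 h. Call this the lost time: the hours at full strength a recipe gives away by its way of addition.

The weak spot? Partner reacts while it is fed, and this reckoning ignores that, so I use it to rank recipes, not to give yields.

And ochre? If nothing reacts in the cold, it loses 12.0 h. Grey's portions arrive 6.00 h late on average, like amber's, but its second portion has 8.00 h. My ranking is violet first, ochre last, amber and grey between.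

The forecast puts the same flasks first and last, and it also places amber above grey, which my ranking leaves open. Its numbers are violet 88.5%, amber 86%, grey 83%, ochre 81.5%, with the ground that “Feeding partner costs little because the order in partner is low and substrate stays high”.

What does the flask give?

    crystals ⇌ target, rate k1*(cs1 - [target]) while solid is left; crystals form when [target] > cs1 (solubility = 2.00 mM, k = 6.34 × 10⁻⁴ s⁻¹)
    partner → decomposed reagent (k = 4.12 × 10⁻⁶ s⁻¹, Ea = 90.0 kJ mol⁻¹)
    substrate → decomposition product (k = 9.23 × 10⁻⁹ s⁻¹, Ea = 118 kJ mol⁻¹)
    substrate + partner → target, rate k4*[substrate]*[partner]^0.5 (k = 8.99 × 10⁻⁴ L⁰·⁵ mol⁻⁰·⁵ s⁻¹, Ea = 53.0 kJ mol⁻¹)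
    (constants at 0 °C)

Violet gives 92.3%, more than amber's 87.6%, grey's 84.8% and ochre's 83.0%. At 12.0 h, the end of the feed, violet holds 75.8% target and amber 65.9%, crystals counted. Violet's lost time of 4.00 h against amber's 6.00 h goes with an end gap of 4.7 percentage points. Ochre, with a lost time of 12.0 h, still has 96.4% substrate at 12.0 h and ends with 17.0%, against 7.71% in violet.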